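**Retrosynthetic overview**
- The target is reached by global desilylation of its hexa-TBS ether; the C3=C4 double bond comes from dehydration of an all-cis 4-hydroxytetralin (benzylic β-hydroxy ketone).
- Ring B (C1–C2–C3–C4–C4a–C8a) is closed last by an enantioselective photoenolization/Diels–Alder reaction that forms C4–C3 and C1–C2 between an ortho-formyl diarylmethane (rings A and C in place) and a (Z)-1,2-diaroylethene.
- Enabling feature: C4 (alkene CH) and C1 (diarylmethine) are the two benzylic carbons on the neighbouring ring A atoms C4a and C8a. A formyl group on C4a and the doubly benzylic C1–H therefore stand 1,5 to each other, and light turns them into a hydroxy-o-quinodimethane. C2 and C3 carry the same aroyl group, so the dienophile is symmetrical and its Z geometry becomes the 1,2-cis relation.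
- The aldehyde comes from Negishi coupling of a ring A iodide (directed ortho-lithiation of silylated 5-hydroxyvanillin) with a ring C benzylzinc reagent (directed lithiation/hydroxymethylation of silylated 3-methoxycatechol).
- The dienophile comes from oxidative opening of a 2,5-diarylfuran, a temporary ring that guarantees Z, itself made by twofold Suzuki coupling. Order of ring formation: furan (made, then opened), then ring B.

Key step: step 9

Conventions: TBS = tert-butyldimethylsilyl. Target numbering is used for the carbocycle throughout: C1 (aryl-bearing CH), C2, C3, C4 (alkene CH); ring A = C4a–C8a (6-O, 7-O, 8-OMe); ring C = the 2-methoxy-3,4-dioxygenated aryl group on C1.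

Remark: the SMILES encodes the 1,2-cis (1S,2S) isomer, which is expected to be less stable than the trans epimer, so no enolizing conditions are used once C2 is set. The enantiomer of the TADDOL ligand that leads to the (1S,2S) isomer is assigned from the first run.

**Step 1**
Reactants: 1 3,4-dihydroxy-5-methoxybenzaldehyde (5-hydroxyvanillin)
Product: 2 3,4-bis(TBSO)-5-methoxybenzaldehyde
Conditions: TBSCl (2.4 equiv), imidazole (5 equiv), DMF, 0 → 25 °C
Reagents that add atoms: tert-butyldimethylsilyl chloride, CC(C)(C)[Si](C)(C)Cl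
Why: Silyl ether formation on both phenols leaves the aldehyde untouched; TBS ethers are chosen because they do not direct lithiation and can be removed at the end with weakly acidic fluoride.

**Step 2**
Reactants: 2 3,4-bis(TBSO)-5-methoxybenzaldehyde
Product: 5 4,5-bis(TBSO)-2-iodo-3-methoxybenzaldehyde, via lithium amino alkoxide 3 (not isolated), via ring-lithiated amino alkoxide 4 (not isolated)
Conditions: LiN(Me)CH2CH2NMe2 (1.1 equiv, from the amine and n-BuLi), THF, −20 °C; n-BuLi (3 equiv), −20 °C; I2, −78 → 0 °C; H2O, aq. Na2S2O3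
Reagents that add atoms: iodine, II
Why: α-Amino alkoxide directed ortho-lithiation: the lithium hemiaminal masks the aldehyde and, together with OMe, directs n-BuLi to the ring carbon between them (the other ortho position is flanked by a bulky, non-coordinating OTBS group), and iodine quench with aqueous hydrolysis of the hemiaminal should give the 2-iodo aldehyde.

**Step 3**
Reactants: 6 3-methoxybenzene-1,2-diol (3-methoxycatechol)
Product: 7 1,2-bis(TBSO)-3-methoxybenzene
Conditions: TBSCl (2.4 equiv), imidazole (5 equiv), DMF, 0 → 25 °C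
Reagents that add atoms: tert-butyldimethylsilyl chloride, CC(C)(C)[Si](C)(C)Cl
Why: Silyl ether formation on both catechol hydroxyls, leaving OMe as the only group able to direct the lithiation of the next step.

**Step 4**
Reactants: 7 1,2-bis(TBSO)-3-methoxybenzene
Product: 9 [3,4-bis(TBSO)-2-methoxyphenyl]methanol, via aryllithium 8 (not isolated)
Conditions: n-BuLi (1.2 equiv), TMEDA, THF, −20 → 0 °C; (CH2O)n, −78 → 25 °C; H2O
Reagents that add atoms: formaldehyde (as paraformaldehyde), C=O
Why: Directed ortho-metalation: OMe directs lithiation to its only free ortho position (silyloxy groups are poor directors, as in the lithiation of 1,2,3-trialkoxybenzenes next to a terminal ether), and the aryllithium is hydroxymethylated by formaldehyde.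

**Step 5**
Reactants: 9 [3,4-bis(TBSO)-2-methoxyphenyl]methanol
Product: 10 1-(bromomethyl)-3,4-bis(TBSO)-2-methoxybenzene
Conditions: CBr4 (1.2 equiv), PPh3 (1.25 equiv), CH2Cl2, 0 °C; short filtration, used at once
Reagents that add atoms: tetrabromomethane, BrC(Br)(Br)Br
Why: Appel reaction: bromide displaces the alkoxyphosphonium ion under neutral conditions that aryl silyl ethers tolerate; the electron-rich benzylic bromide is not stored.

**Step 6**
Reactants: 10 1-(bromomethyl)-3,4-bis(TBSO)-2-methoxybenzene; 5 4,5-bis(TBSO)-2-iodo-3-methoxybenzaldehyde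
Product: 12 4,5-bis(TBSO)-2-{[3,4-bis(TBSO)-2-methoxyphenyl]methyl}-3-methoxybenzaldehyde, via benzylzinc bromide 11 (not isolated)
Conditions: Zn dust, LiCl, THF, 0 → 25 °C; then 5, Pd(OAc)2 (2 mol%), SPhos (4 mol%), THF, 25 °C
Reagents that add atoms: none
Why: Negishi cross-coupling: LiCl-assisted zinc insertion gives the benzylic zinc reagent, which adds only slowly to the free aldehyde at 25 °C, while Pd/SPhos should couple it quickly with the doubly ortho-substituted aryl iodide to give the diarylmethane.

**Step 7**
Reactants: 13 2,5-dibromofuran; 14 [4-(TBSO)phenyl]boronic acid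
Product: 15 2,5-bis[4-(TBSO)phenyl]furan
Conditions: 14 (2.4 equiv), Pd(PPh3)4 (5 mol%), K3PO4, toluene/H2O, 80 °C
Reagents that add atoms: none
Why: Twofold Suzuki–Miyaura coupling at the activated α-C–Br bonds of the furan; phosphate base should spare the aryl silyl ethers.

**Step 8**
Reactants: 15 2,5-bis[4-(TBSO)phenyl]furan
Product: 16 (2Z)-1,4-bis[4-(TBSO)phenyl]but-2-ene-1,4-dione
Conditions: mCPBA (1.1 equiv), NaHCO3, CH2Cl2, 0 °C, dark
Reagents that add atoms: meta-chloroperbenzoic acid, OOC(=O)c1cccc(Cl)c1
Why: Oxidative ring opening of a 2,5-diarylfuran (epoxidation of the furan and opening of the oxirane) gives the ene-1,4-dione whose double bond is the former ring C3–C4 bond and is therefore Z; buffered, cold and dark conditions should prevent isomerization to the E isomer.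

**Step 9**
Reactants: 12 4,5-bis(TBSO)-2-{[3,4-bis(TBSO)-2-methoxyphenyl]methyl}-3-methoxybenzaldehyde; 16 (2Z)-1,4-bis[4-(TBSO)phenyl]but-2-ene-1,4-dione
Product: 18 all-cis (1S,2S,3S,4S)-4-hydroxytetralin cycloadduct, via photoenol 17 (not isolated)
Conditions: TADDOL (1.3 equiv, using the enantiomer that gives the drawn configuration of 18), Ti(OiPr)4 (1.2 equiv), toluene, 25 °C, i-PrOH removed in vacuo [gives (TADDOLate)Ti(OiPr)2]; 12 (1.0 equiv), 16 (1.5 equiv), hν (365 nm LED), degassed toluene, −20 °C; aq. NaHCO3
Reagents that add atoms: none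
Why: Proposed new method: irradiation of 12 in its n,π* band triggers 1,5-hydrogen transfer from the doubly benzylic CH2 to the carbonyl oxygen and gives the hydroxy-o-quinodimethane 17, which the titanium TADDOLate holds through the dienol oxygen while one carbonyl group of 16 binds to the same metal, and a templated endo [4+2] cycloaddition then forms C1–C2 and C4–C3 (the Ti-bound carbonyl becomes the C3 aroyl group). The closest known reaction type is the Ti(OiPr)4-promoted photoenolization/Diels–Alder reaction of electron-rich 2-methylbenzaldehydes with enones and its TADDOL-controlled enantioselective variant; not yet shown are a diene terminus that carries an aryl group (so that a stereocentre arises at the former benzylic carbon) and an acyclic (Z)-1,2-diaroylethene as dienophile. Ring B is closed as a six-membered carbocycle by intermolecular [4+2] cycloaddition, both new σ bonds arising on one face of the diene and one face of the alkene. Suprafacial addition to the Z alkene places the two aroyl groups cis, the endo arrangement enforced by the Ti bridge places them cis to the outward OH and aryl groups (all-cis adduct), and the C2-symmetric TADDOLate blocks one face of the Ti-bound diene so that C1 is formed S; because the C1/C2 relation is fixed in the first, Ti-bridged bond-forming event, it holds even if bond formation is asynchronous. No regiochemical question arises since 16 is symmetrical; the Z geometry of 16 is kept because 365 nm light returns any E isomer, the stronger absorber, to the Z form; the ring C aryl group takes the outward position because the inward one would collide with the enol C–H across the diene; and only the long-lived (E)-enol is trapped, the (Z)-enol reverting to 12 by 1,5-H shift.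

**Step 10**
Reactants: 18 all-cis (1S,2S,3S,4S)-4-hydroxytetralin cycloadduct
Product: 19 hexa-TBS ether of the target, (1S,2S)
Conditions: Martin sulfurane Ph2S[OC(CF3)2Ph]2 (1.5 equiv), CH2Cl2, 0 → 25 °C
Reagents that add atoms: none
Why: Dehydration of a benzylic β-hydroxy ketone with Martin sulfurane: the alkoxysulfurane ionizes at the benzylic C4 (para-silyloxy assistance) and loses the only β-hydrogen, the C3–H α to the ketone, giving the aryl-conjugated enone under neutral conditions, so that the C1 and C2 stereocentres should stay untouched.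

**Step 11**
Reactants: 19 hexa-TBS ether of the target
Product: 20 target
Conditions: Et3N·3HF (excess), THF/MeCN, 0 → 25 °C, argon; pH 5 buffer work-up with degassed solvents
Reagents that add atoms: none
Why: Fluoride-mediated desilylation of the six aryl silyl ethers (driven by the Si–F bond) in a weakly acidic medium that keeps the phenols protonated and should avoid enolization at C2; no stereocentre is touched.

**Compound list**
1 | 3,4-dihydroxy-5-methoxybenzaldehyde (5-hydroxyvanillin) | COc1cc(C=O)cc(O)c1O | starting material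
2 | 3,4-bis(tert-butyldimethylsilyloxy)-5-methoxybenzaldehyde | COc1cc(C=O)cc(O[Si](C)(C)C(C)(C)C)c1O[Si](C)(C)C(C)(C)C | intermediate
3 | lithium α-amino alkoxide of 2, ArCH(OLi)N(Me)CH2CH2NMe2 (not isolated) | [Li]OC(N(C)CCN(C)C)c1cc(OC)c(O[Si](C)(C)C(C)(C)C)c(O[Si](C)(C)C(C)(C)C)c1 | intermediate
4 | 3 lithiated at the ring carbon between the carbinol carbon and OMe (not isolated) | [Li]OC(N(C)CCN(C)C)c1c([Li])c(OC)c(O[Si](C)(C)C(C)(C)C)c(O[Si](C)(C)C(C)(C)C)c1 | intermediate
5 | 4,5-bis(tert-butyldimethylsilyloxy)-2-iodo-3-methoxybenzaldehyde | COc1c(I)c(C=O)cc(O[Si](C)(C)C(C)(C)C)c1O[Si](C)(C)C(C)(C)C | intermediate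
6 | 3-methoxybenzene-1,2-diol (3-methoxycatechol) | COc1cccc(O)c1O | starting material
7 | 1,2-bis(tert-butyldimethylsilyloxy)-3-methoxybenzene | COc1cccc(O[Si](C)(C)C(C)(C)C)c1O[Si](C)(C)C(C)(C)C | intermediate
8 | [3,4-bis(tert-butyldimethylsilyloxy)-2-methoxyphenyl]lithium (not isolated) | [Li]c1ccc(O[Si](C)(C)C(C)(C)C)c(O[Si](C)(C)C(C)(C)C)c1OC | intermediate
9 | [3,4-bis(tert-butyldimethylsilyloxy)-2-methoxyphenyl]methanol | COc1c(CO)ccc(O[Si](C)(C)C(C)(C)C)c1O[Si](C)(C)C(C)(C)C | intermediate
10 | 1-(bromomethyl)-3,4-bis(tert-butyldimethylsilyloxy)-2-methoxybenzene | COc1c(CBr)ccc(O[Si](C)(C)C(C)(C)C)c1O[Si](C)(C)C(C)(C)C | intermediate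
11 | [3,4-bis(tert-butyldimethylsilyloxy)-2-methoxybenzyl]zinc bromide (not isolated) | COc1c(C[Zn]Br)ccc(O[Si](C)(C)C(C)(C)C)c1O[Si](C)(C)C(C)(C)C | intermediate
12 | 4,5-bis(tert-butyldimethylsilyloxy)-2-{[3,4-bis(tert-butyldimethylsilyloxy)-2-methoxyphenyl]methyl}-3-methoxybenzaldehyde | COc1c(Cc2c(C=O)cc(O[Si](C)(C)C(C)(C)C)c(O[Si](C)(C)C(C)(C)C)c2OC)ccc(O[Si](C)(C)C(C)(C)C)c1O[Si](C)(C)C(C)(C)C | intermediate
13 | 2,5-dibromofuran | Brc1ccc(Br)o1 | starting material
14 | [4-(tert-butyldimethylsilyloxy)phenyl]boronic acid | CC(C)(C)[Si](C)(C)Oc1ccc(B(O)O)cc1 | starting material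
15 | 2,5-bis[4-(tert-butyldimethylsilyloxy)phenyl]furan | CC(C)(C)[Si](C)(C)Oc1ccc(-c2ccc(-c3ccc(O[Si](C)(C)C(C)(C)C)cc3)o2)cc1 | intermediate
16 | (2Z)-1,4-bis[4-(tert-butyldimethylsilyloxy)phenyl]but-2-ene-1,4-dione | CC(C)(C)[Si](C)(C)Oc1ccc(C(=O)/C=C\C(=O)c2ccc(O[Si](C)(C)C(C)(C)C)cc2)cc1 | intermediate
17 | photoenol of 12: 5-(hydroxymethylidene)-6-(arylmethylidene)cyclohexa-1,3-diene with OH and the ring C aryl group both outward, (E)-enol (not isolated) | O/C=C1/C(=C/c2ccc(O[Si](C)(C)C(C)(C)C)c(O[Si](C)(C)C(C)(C)C)c2OC)C(OC)=C(O[Si](C)(C)C(C)(C)C)C(O[Si](C)(C)C(C)(C)C)=C1 | intermediate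
18 | {(1S,2S,3S,4S)-6,7-bis(TBSO)-1-[3,4-bis(TBSO)-2-methoxyphenyl]-4-hydroxy-8-methoxy-1,2,3,4-tetrahydronaphthalene-2,3-diyl}bis{[4-(TBSO)phenyl]methanone}, the four ring substituents all cis | COc1c([C@H]2c3c(cc(O[Si](C)(C)C(C)(C)C)c(O[Si](C)(C)C(C)(C)C)c3OC)[C@@H](O)[C@@H](C(=O)c3ccc(O[Si](C)(C)C(C)(C)C)cc3)[C@H]2C(=O)c2ccc(O[Si](C)(C)C(C)(C)C)cc2)ccc(O[Si](C)(C)C(C)(C)C)c1O[Si](C)(C)C(C)(C)C | intermediate
19 | {(1S,2S)-6,7-bis(TBSO)-1-[3,4-bis(TBSO)-2-methoxyphenyl]-8-methoxy-1,2-dihydronaphthalene-2,3-diyl}bis{[4-(TBSO)phenyl]methanone}, 1,2-cis | COc1c([C@H]2c3c(cc(O[Si](C)(C)C(C)(C)C)c(O[Si](C)(C)C(C)(C)C)c3OC)C=C(C(=O)c3ccc(O[Si](C)(C)C(C)(C)C)cc3)[C@H]2C(=O)c2ccc(O[Si](C)(C)C(C)(C)C)cc2)ccc(O[Si](C)(C)C(C)(C)C)c1O[Si](C)(C)C(C)(C)C | intermediate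
20 | [(1S,2S)-1-(3,4-dihydroxy-2-methoxyphenyl)-6,7-dihydroxy-8-methoxy-1,2-dihydronaphthalene-2,3-diyl]bis[(4-hydroxyphenyl)methanone] | COc1c([C@H]2c3c(cc(O)c(O)c3OC)C=C(C(=O)c3ccc(O)cc3)[C@H]2C(=O)c2ccc(O)cc2)ccc(O)c1O | target

**Step count and risks**
Total step count: 11. Longest linear sequence: 7 steps (steps 3, 4, 5, 6, 9, 10, 11, from 6).

Steps most likely to fail:

1. Step 9 (proposed new method). What may go wrong: poor facial selectivity on the titanium-bound diene, whose aryl-bearing terminus is more crowded than in the known cases, and scrambling of the dienophile geometry by triplet energy transfer from the excited aldehyde. Fallback with known chemistry: setting out from 12 and 16, the ligand-free Ti(OiPr)4-promoted photoenolization/Diels–Alder reaction (365 nm, toluene) should give the all-cis adduct as the racemate, that is 18 together with its enantiomer F1. The two are separated by preparative chromatography on a chiral stationary phase, and 18 comes back to the route at step 10. Any 2,3-trans adduct that arises from the E dienophile is carried through the fallback of step 10, which resets C2.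

2. Step 10. What may go wrong: epimerization at C2, which after formation of the enone is α to one ketone and vinylogously activated, to the thermodynamically preferred trans isomer. Fallback: setting out from 18, the elimination is run under deliberately equilibrating conditions (MsCl, Et3N, CH2Cl2, 0 °C, then DBU, 25 °C) so that all material converges on the (1S,2R)-trans epimer F2. Deprotonation with KN(SiMe3)2 in THF at −78 °C gives the potassium enolate F3. Inverse quench into cold AcOH/THF should protonate C2 on the face opposite the pseudoaxial C1 aryl group (kinetic protonation, as used for 1-aryl-2-acyl tetralins), giving the cis compound 19, where the route is rejoined.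

3. Step 11. What may go wrong: enolization at C2 and air oxidation of the freed catechols during the sixfold desilylation of the sensitive dihydronaphthalene. Fallback: the order is reversed. Setting out from 18, desilylation with Et3N·3HF gives the hexaphenol alcohol F4, whose stereocentres are α to ordinary saturated ketones. Mild acid (pyridinium p-toluenesulfonate, acetone, 25 °C, argon) should then dehydrate it through the para-quinone methide formed from the 7-OH group and C4, with loss of the C3–H, and deliver 20 directly.

**Further compounds**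
F1 | step 9 | enantiomer of 18, (1R,2R,3R,4R), formed with 18 as the racemate | COc1c([C@@H]2c3c(cc(O[Si](C)(C)C(C)(C)C)c(O[Si](C)(C)C(C)(C)C)c3OC)[C@H](O)[C@H](C(=O)c3ccc(O[Si](C)(C)C(C)(C)C)cc3)[C@@H]2C(=O)c2ccc(O[Si](C)(C)C(C)(C)C)cc2)ccc(O[Si](C)(C)C(C)(C)C)c1O[Si](C)(C)C(C)(C)C
F2 | step 10 | (1S,2R)-trans epimer of 19 | COc1c([C@H]2c3c(cc(O[Si](C)(C)C(C)(C)C)c(O[Si](C)(C)C(C)(C)C)c3OC)C=C(C(=O)c3ccc(O[Si](C)(C)C(C)(C)C)cc3)[C@@H]2C(=O)c2ccc(O[Si](C)(C)C(C)(C)C)cc2)ccc(O[Si](C)(C)C(C)(C)C)c1O[Si](C)(C)C(C)(C)C
F3 | step 10 | potassium enolate of the C2 aroyl group of F2, drawn as the (Z)-enolate, C1 unchanged | COc1c([C@H]2c3c(cc(O[Si](C)(C)C(C)(C)C)c(O[Si](C)(C)C(C)(C)C)c3OC)C=C(C(=O)c3ccc(O[Si](C)(C)C(C)(C)C)cc3)/C2=C(\O[K])c2ccc(O[Si](C)(C)C(C)(C)C)cc2)ccc(O[Si](C)(C)C(C)(C)C)c1O[Si](C)(C)C(C)(C)C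
F4 | step 11 | hexaphenol alcohol, the fully desilylated all-cis adduct | COc1c([C@H]2c3c(cc(O)c(O)c3OC)[C@@H](O)[C@@H](C(=O)c3ccc(O)cc3)[C@H]2C(=O)c2ccc(O)cc2)ccc(O)c1O
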